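**Plan**

1. Retrosynthesis: the C11–C12 bond (Wittig, then diimide) and the C9=C11 bond (methylenation, then hydroboration) detach the C12–C15 acid. The 2,3-diol goes back to a 2-ene (OsO4), this to a C3 ketone, and the C19 acetate to a C19 aldehyde.
2. Enabling feature: ring A then holds the array O=C3–C4(CH3)(C19H=O), a quaternary C4 with a one-carbon carbonyl branch beside a ring carbonyl. This is the product pattern of a 1,2-acyl shift, so C19 can have been a ring atom between C3 and C4 of a seven-membered epoxy ketone (C3–C19 broken, C3–C4 made in one event).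
3. Forward order: ring B is (S)-carvone; C10 is made quaternary by methylation and allylation; the allyl arm is grown to a vinyl carbinol; metathesis with the isopropenyl group (C4, C18) closes the seven-membered ring; directed epoxidation, oxidation and BF3 contract it to ring A; dihydroxylation and the side chain follow.
4. Stereochemistry: C5 from (S)-carvone; C10 by alkylation anti to isopropenyl; a temporary C3 carbinol (ligand control) steers the epoxide syn to the C10 methyl and the stereospecific shift converts it into C4; C2 and C3 by OsO4 anti to the axial C19/C20 groups; C9 by hydroboration anti to C20; C13 from (R)-methyl hydrogen 3-methylglutarate.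

Key step: step 8

Remark: labdane numbering (C1–C20; C17 on C8, C18/C19 on C4, C20 on C10) is used for all bicyclic compounds, the seven-membered-ring precursors included. The target is read as an ent-labdane, which fixes (S)-carvone as the ring B source; (R)-methyl hydrogen 3-methylglutarate and (−)-MIB are assumed to be purchasable.

**Route**

Step 1
Reactants: 1 (S)-carvone
Product: 3 trans-6-methylcarvone, via lithium dienolate 2 (not isolated)
Conditions: LiN(i-Pr)2, THF, −78 °C; MeI, −78 to 0 °C
Reagents that add atoms: iodomethane, CI
Why: Enolate alkylation: kinetic α′-deprotonation gives the cross-conjugated dienolate 2, which is C-methylated at C6 (the future C10); the trans isomer should predominate but either C6 epimer serves because this centre is re-enolised in step 2, while C5 of (S)-carvone is kept as C5 of the target.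

Step 2
Reactants: 3 trans-6-methylcarvone
Product: 5 allylated ketone (6-allyl-6-methylcarvone; allyl trans to isopropenyl), via lithium enolate 4 (not isolated)
Conditions: LiN(i-Pr)2, THF/DMPU, −78 °C; allyl bromide, −78 °C to rt
Reagents that add atoms: allyl bromide, C=CCBr
Why: Second enolate alkylation: allyl bromide should attack the tetrasubstituted enolate 4 from the face opposite the adjacent isopropenyl group, which sets the quaternary carbon (future C10) with the methyl cis and the three-carbon arm (future C1–C3) trans to isopropenyl.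

Step 3
Reactants: 5 allylated ketone
Product: 6 keto aldehyde (3-oxopropyl arm on C10)
Conditions: PdCl2(PhCN)2 (10 mol %), CuCl2·2H2O (10 mol %), AgNO2 (5 mol %), O2 (1 atm), t-BuOH/MeNO2 15:1, rt
Reagents that add atoms: dioxygen, O=O
Why: Aldehyde-selective (nitrite-co-catalysed) Wacker oxidation should convert the only monosubstituted alkene into the anti-Markovnikov aldehyde, since the 1,1-disubstituted isopropenyl group and the electron-poor enone alkene are poor substrates.

Step 4
Reactants: 6 keto aldehyde
Product: 7 vinyl carbinol (3R)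
Conditions: ZnCl2, CH2=CHMgBr, Et2O, 0 °C; N,N,N′,N′-tetraethylethylenediamine; then 6, (−)-MIB (5 mol %), toluene, 0 °C
Reagents that add atoms: vinylmagnesium bromide, C=C[Mg]Br (vinyl group, passed on through divinylzinc, C=C[Zn]C=C)
Why: Catalytic enantioselective alkenylzinc addition: the amino-alcohol–zinc complex should deliver the vinyl group to the Si face of the aldehyde (the sense this ligand shows with other organozincs), giving the 3R carbinol irrespective of the remote ring stereocentres, and the hindered ketone does not react with organozincs.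

Step 5
Reactants: 7 vinyl carbinol
Product: 8 cycloheptenol (seven-membered ring C4=C19–C3–C2–C1–C10–C5; 3-OH cis to the C10 methyl)
Conditions: second-generation Grubbs catalyst (H2IMes)(PCy3)Cl2Ru=CHPh (5 mol %), CH2Cl2 (0.005 M), 40 °C
Reagents that add atoms: none
Why: Ring-closing metathesis between the vinyl carbinol and the isopropenyl group, held on adjacent equatorial bonds of the cyclohexenone, should close the trisubstituted cycloheptene with loss of ethylene; the enone alkene is electron-poor and trisubstituted and should stay out.

Step 6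
Reactants: 8 cycloheptenol
Product: 9 epoxy alcohol (4,19-epoxide and 3-OH both cis to the C10 methyl)
Conditions: VO(acac)2 (5 mol %), t-BuOOH, CH2Cl2, 0 °C to rt
Reagents that add atoms: tert-butyl hydroperoxide, CC(C)(C)OO
Why: Hydroxyl-directed epoxidation: the vanadium alkoxide of the cyclic allylic alcohol delivers the peroxide oxygen to the alkene face syn to the C3 hydroxyl, which is the face of C4/C19 that carries the C10 methyl, and this electrophilic system does not epoxidise the enone alkene.

Step 7
Reactants: 9 epoxy alcohol
Product: 10 epoxy ketone (3-oxo-4,19-epoxide)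
Conditions: Dess–Martin periodinane, pyridine, CH2Cl2, 0 °C to rt
Reagents that add atoms: none
Why: Dess–Martin oxidation with pyridine buffering converts the secondary carbinol into the C3 ketone without opening the acid-sensitive epoxide, erasing the temporary C3 stereocentre once it has done its directing work.

Step 8
Reactants: 10 epoxy ketone
Product: 11 keto aldehyde (ring A formed; 3,9-dioxo-19-al, CHO cis to C20)
Conditions: BF3·OEt2 (0.3 equiv), CH2Cl2, −40 to 0 °C
Reagents that add atoms: none
Why: BF3 binds the epoxide oxygen and the C4–O bond ionises, because C4 is tertiary whereas a cation at C19 would sit α to the C3 carbonyl; the acyl carbon C3 then shifts from C19 to C4 on the face opposite the departing oxygen while C19 becomes the formyl carbon (House–Meinwald rearrangement of an α,β-epoxy ketone, the reaction that turns isophorone oxide into a 2-formylcyclopentanone). Ring A is not closed by a cyclisation but by contraction of the seven-membered ring: a suprafacial 1,2-acyl shift through a three-centre acyl-bridged transition state excises C19 from the ring and joins C3 to C4. The new quaternary stereocentre C4 is set by inversion at the migration terminus, so the epoxide oxygen placed syn to the C10 methyl in step 6 becomes the axial C19 formyl group cis to C20, with the C18 methyl equatorial. The step needs acyl migration to beat the 1,2-hydride shift from C19 (which would give a 3,19-diketone in the seven-membered ring) and needs regioselective C4–O cleavage; the first is favoured by the high migratory aptitude of acyl groups and the antiperiplanar C19–C3 ring bond, the second by the tertiary centre and the deactivating carbonyl. The product is a non-enolisable β-keto aldehyde that cannot epimerise at C4 and is reduced at once in step 9 to forestall loss of the formyl group.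

Step 9
Reactants: 11 keto aldehyde
Product: 12 hydroxy ketone (19-hydroxy-3,9-dione)
Conditions: NaBH4 (0.3 equiv), MeOH/CH2Cl2 1:1, −78 °C
Reagents that add atoms: none
Why: Chemoselective borohydride reduction: at −78 °C the activated aldehyde should be reduced well before the two α-branched ketones, and the low temperature and absence of strong base avoid retro-Claisen loss of the formyl carbon.

Step 10
Reactants: 12 hydroxy ketone
Product: 13 keto acetate (19-acetoxy-3,9-dione)
Conditions: Ac2O, pyridine, DMAP (cat.), CH2Cl2, 0 °C
Reagents that add atoms: acetic anhydride, CC(=O)OC(C)=O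
Why: DMAP-catalysed acylation installs the C19 acetate of the target at once, which also blocks retro-aldol loss of formaldehyde from the β-hydroxy ketone.

Step 11
Reactants: 13 keto acetate
Product: 15 enol triflate (2-en-3-yl triflate), via potassium enolate 14 (not isolated)
Conditions: KN(SiMe3)2, THF, −78 °C; PhNTf2, −78 to 0 °C
Reagents that add atoms: N-phenylbis(trifluoromethanesulfonimide), O=S(=O)(N(c1ccccc1)S(=O)(=O)C(F)(F)F)C(F)(F)F
Why: Enol triflate formation: the C3 ketone can enolise only toward C2 because C4 is quaternary, the silylamide base is too weak to deprotonate the acetate appreciably and the C9 enone has no α′-hydrogen, so O-sulfonylation of enolate 14 should give the 2-ene triflate.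

Step 12
Reactants: 15 enol triflate
Product: 16 alkene (19-acetoxy-2,7-dien-9-one)
Conditions: Pd(OAc)2 (5 mol %), PPh3 (10 mol %), HCO2H, n-Bu3N, DMF, 60 °C
Reagents that add atoms: none
Why: Palladium-catalysed formate reduction of an enol triflate (oxidative addition, formate exchange, decarboxylation, reductive elimination) should replace OTf by H and leave the 2-ene needed for dihydroxylation, with enone and acetate untouched.

Step 13
Reactants: 16 alkene
Product: 17 diol (2,3-cis-diol trans to C20)
Conditions: OsO4 (2 mol %), N-methylmorpholine N-oxide, acetone/H2O, rt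
Reagents that add atoms: osmium tetroxide, O=[Os](=O)(=O)=O (transfers both oxygens, catalytic); N-methylmorpholine N-oxide, C[N+]1([O-])CCOCC1, and water, O (terminal oxygen sources)
Why: Upjohn dihydroxylation: OsO4 should add suprafacially to the electron-richer cis-disubstituted 2-ene from the face opposite the axial C19 acetoxymethyl and C20 methyl groups, which sets C2 and C3 as the cis-diol trans to C20, while the conjugated 7-ene reacts far more slowly.

Step 14
Reactants: 17 diol
Product: 18 acetonide
Conditions: Me2C(OMe)2, PPTS (cat.), CH2Cl2, rt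
Reagents that add atoms: 2,2-dimethoxypropane, COC(C)(C)OC
Why: Acid-catalysed transketalisation protects the cis-diol as its isopropylidene acetal so that the hydroxyls do not interfere with the organometallic and oxidation steps that follow.

Step 15
Reactants: 18 acetonide
Product: 19 diene (exocyclic C9=C11)
Conditions: Zn, CH2Br2, TiCl4, THF/CH2Cl2, 0 °C to rt
Reagents that add atoms: dibromomethane, BrCBr
Why: Lombardo methylenation with the Zn/CH2Br2/TiCl4 reagent is non-basic and selective for ketones over esters, so the hindered C9 carbonyl should become the exocyclic alkene without touching the acetate or epimerising anything.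

Step 16
Reactants: 19 diene
Product: 21 primary alcohol (C11–OH; C9 side arm cis to C20), via B-alkyl-9-BBN 20 (not isolated)
Conditions: 9-BBN, THF, 0 °C to rt; then H2O2 (30 %), aq. NaOAc, 0 °C to rt
Reagents that add atoms: hydrogen peroxide, OO
Why: Hydroboration–oxidation: 9-BBN should add to the terminal C11 of the exocyclic alkene (anti-Markovnikov, trisubstituted 7-ene left alone) and deliver hydrogen to C9 from the face opposite the axial C10 methyl, which sets C9 with the CH2OH arm equatorial and cis to C20, and buffered peroxide spares the acetate.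

Step 17
Reactants: 21 primary alcohol
Product: 22 aldehyde (C11 aldehyde)
Conditions: Dess–Martin periodinane, pyridine, CH2Cl2, 0 °C
Reagents that add atoms: none
Why: Dess–Martin oxidation under pyridine buffering gives the β,γ-unsaturated aldehyde under conditions mild enough to avoid epimerisation at C9 or migration of the 7-ene into conjugation.

Step 18
Reactants: 23 (R)-methyl hydrogen 3-methylglutarate
Product: 25 methyl (S)-4-bromo-3-methylbutanoate, via mercury dicarboxylate 24 (not isolated)
Conditions: HgO, Br2, CCl4, 77 °C, dark
Reagents that add atoms: bromine, BrBr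
Why: Hunsdiecker reaction (Cristol–Firth variant): the mercury carboxylate is brominated to the acyl hypobromite, which loses CO2 in a radical chain to give the primary bromide; the β-stereocentre is not involved, so the configuration of 23 is kept (the descriptor becomes S only by priority).

Step 19
Reactants: 25 methyl (S)-4-bromo-3-methylbutanoate
Product: 27 carboxy phosphonium bromide, via phosphonium ester 26 (not isolated)
Conditions: PPh3, MeCN, 82 °C; then 48 % aq. HBr, 100 °C
Reagents that add atoms: triphenylphosphine, c1ccc(cc1)P(c1ccccc1)c1ccccc1; water, O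
Why: SN2 quaternisation of the primary bromide by triphenylphosphine followed by acid hydrolysis of the methyl ester gives the carboxy phosphonium salt, so that the Wittig step delivers the free C15 acid and no ester has to be cleaved later beside the C19 acetate.

Step 20
Reactants: 22 aldehyde; 27 carboxy phosphonium bromide
Product: 29 alkenoic acid (Z-C11=C12), via ylide carboxylate 28 (not isolated)
Conditions: 27, NaN(SiMe3)2 (2.0 equiv), THF, 0 °C; then 22, −78 °C to rt; aq. NaH2PO4
Reagents that add atoms: none
Why: Wittig olefination: two equivalents of base give the carboxylate ylide 28, whose non-stabilised ylide carbon should add to the aldehyde at low temperature faster than it enolises it, forming the C11=C12 bond (Z expected, geometry irrelevant) with C13 untouched.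

Step 21
Reactants: 29 alkenoic acid
Product: 30 saturated acid (acetonide)
Conditions: 2-nitrobenzenesulfonylhydrazide, Et3N, CH2Cl2, rt
Reagents that add atoms: none
Why: Diimide reduction: concerted syn transfer of H2 from HN=NH is strongly favoured for the cis-disubstituted C11=C12 alkene over the trisubstituted ring alkene and tolerates the acid, acetate and acetonide.

Step 22
Reactants: 30 saturated acid (acetonide)
Product: 31 CNP0164890.1
Conditions: AcOH/H2O 4:1, 45 °C
Reagents that add atoms: none
Why: Mild aqueous acid hydrolysis of the isopropylidene acetal should free the 2,3-diol without cleaving the C19 acetate or moving the 7-ene, giving the target.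

**Compound list**

1 | (S)-(+)-carvone, (5S)-2-methyl-5-(prop-1-en-2-yl)cyclohex-2-en-1-one | C=C(C)[C@H]1CC=C(C)C(=O)C1 | starting material
2 | lithium dienolate of 1 (O–Li on C1, C1=C6 and C2=C3) | C=C(C)[C@H]1CC=C(C)C(O[Li])=C1 | intermediate
3 | trans-6-methylcarvone, (5S,6R)-2,6-dimethyl-5-(prop-1-en-2-yl)cyclohex-2-en-1-one (minor cis epimer carried along) | C=C(C)[C@H]1CC=C(C)C(=O)[C@@H]1C | intermediate
4 | lithium enolate of 3 (C1=C6) | C=C(C)[C@H]1CC=C(C)C(O[Li])=C1C | intermediate
5 | (5R,6R)-6-allyl-2,6-dimethyl-5-(prop-1-en-2-yl)cyclohex-2-en-1-one (allyl trans, methyl cis to isopropenyl) | C=C(C)[C@H]1CC=C(C)C(=O)[C@]1(C)CC=C | intermediate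
6 | (5R,6R)-2,6-dimethyl-6-(3-oxopropyl)-5-(prop-1-en-2-yl)cyclohex-2-en-1-one | C=C(C)[C@H]1CC=C(C)C(=O)[C@]1(C)CCC=O | intermediate
7 | (5R,6R)-6-[(3R)-3-hydroxypent-4-en-1-yl]-2,6-dimethyl-5-(prop-1-en-2-yl)cyclohex-2-en-1-one | C=C(C)[C@H]1CC=C(C)C(=O)[C@]1(C)CC[C@@H](O)C=C | intermediate
8 | trans-fused 6–7 bicyclic dienone alcohol: seven-membered ring C4(CH3)=C19H–C3H(OH)–C2H2–C1H2–C10–C5 fused to the carvone enone ring, 3-OH (3R) cis to the C10 methyl | CC1=C[C@H](O)CC[C@@]2(C)C(=O)C(C)=CC[C@H]12 | intermediate
9 | 4,19-epoxide of 8, epoxide oxygen and 3-OH both cis to the C10 methyl | C[C@@]12O[C@@H]1[C@H](O)CC[C@@]3(C)C(=O)C(C)=CC[C@H]23 | intermediate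
10 | 3-ketone of 9 (α,β-epoxy ketone, epoxide cis to the C10 methyl) | C[C@@]12O[C@@H]1C(=O)CC[C@@]3(C)C(=O)C(C)=CC[C@H]23 | intermediate
11 | trans-decalin keto aldehyde: 4,8,10-trimethyl-3,9-dioxo-7-ene with C19 formyl on C4 cis to C20, H-5 trans to C20 | O=C[C@@]1(C)[C@H]2CC=C(C)C(=O)[C@]2(C)CCC1=O | intermediate
12 | 19-hydroxy analogue of 11 (C19 CH2OH) | OC[C@@]1(C)[C@H]2CC=C(C)C(=O)[C@]2(C)CCC1=O | intermediate
13 | 19-acetate of 12 | CC(=O)OC[C@@]1(C)[C@H]2CC=C(C)C(=O)[C@]2(C)CCC1=O | intermediate
14 | potassium C2=C3 enolate of 13 | CC(=O)OC[C@@]1(C)[C@H]2CC=C(C)C(=O)[C@]2(C)CC=C1O[K] | intermediate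
15 | 2-en-3-yl triflate of 13 | CC(=O)OC[C@@]1(C)[C@H]2CC=C(C)C(=O)[C@]2(C)CC=C1OS(=O)(=O)C(F)(F)F | intermediate
16 | 19-acetoxy-2,7-dien-9-one (ring A 2-ene) | CC(=O)OC[C@@]1(C)[C@H]2CC=C(C)C(=O)[C@]2(C)CC=C1 | intermediate
17 | 19-acetoxy-2,3-dihydroxy-7-en-9-one, 2,3-diol cis and trans to C20 | CC(=O)OC[C@@]1(C)[C@H]2CC=C(C)C(=O)[C@]2(C)C[C@H](O)[C@@H]1O | intermediate
18 | 2,3-O-isopropylidene derivative of 17 | CC(=O)OC[C@@]1(C)[C@H]2CC=C(C)C(=O)[C@]2(C)C[C@@H]3OC(C)(C)O[C@H]13 | intermediate
19 | 9-methylene-7-ene (C9=C11 exocyclic diene) from 18 | CC(=O)OC[C@@]1(C)[C@H]2CC=C(C)C(=C)[C@]2(C)C[C@@H]3OC(C)(C)O[C@H]13 | intermediate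
20 | C11-(9-borabicyclo[3.3.1]nonan-9-yl) adduct of 19, H-9 trans to C20 | CC(=O)OC[C@@]1(C)[C@H]2CC=C(C)[C@@H](CB3C4CCCC3CCC4)[C@]2(C)C[C@@H]5OC(C)(C)O[C@H]15 | intermediate
21 | C11 primary alcohol (drimenol-type, CH2OH on C9 cis to C20) | CC(=O)OC[C@@]1(C)[C@H]2CC=C(C)[C@@H](CO)[C@]2(C)C[C@@H]3OC(C)(C)O[C@H]13 | intermediate
22 | C11 aldehyde from 21 | CC(=O)OC[C@@]1(C)[C@H]2CC=C(C)[C@@H](C=O)[C@]2(C)C[C@@H]3OC(C)(C)O[C@H]13 | intermediate
23 | (R)-methyl hydrogen 3-methylglutarate, (3R)-5-methoxy-3-methyl-5-oxopentanoic acid | COC(=O)C[C@H](C)CC(=O)O | starting material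
24 | mercury bis-carboxylate of 23 | COC(=O)C[C@H](C)CC(=O)O[Hg]OC(=O)C[C@@H](C)CC(=O)OC | intermediate
25 | methyl (S)-4-bromo-3-methylbutanoate | COC(=O)C[C@H](C)CBr | intermediate
26 | [(2S)-4-methoxy-2-methyl-4-oxobutyl]triphenylphosphonium bromide | COC(=O)C[C@H](C)C[P+](c1ccccc1)(c1ccccc1)c1ccccc1.[Br-] | intermediate
27 | [(2S)-3-carboxy-2-methylpropyl]triphenylphosphonium bromide | OC(=O)C[C@H](C)C[P+](c1ccccc1)(c1ccccc1)c1ccccc1.[Br-] | intermediate
28 | sodium carboxylate ylide from 27 | [Na+].[O-]C(=O)C[C@H](C)C=P(c1ccccc1)(c1ccccc1)c1ccccc1 | intermediate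
29 | (11Z)-11,12-didehydro acid, acetonide and 19-acetate in place | CC(=O)OC[C@@]1(C)[C@H]2CC=C(C)[C@@H](/C=C\[C@@H](C)CC(=O)O)[C@]2(C)C[C@@H]3OC(C)(C)O[C@H]13 | intermediate
30 | 2,3-O-isopropylidene derivative of the target | CC(=O)OC[C@@]1(C)[C@H]2CC=C(C)[C@@H](CC[C@@H](C)CC(=O)O)[C@]2(C)C[C@@H]3OC(C)(C)O[C@H]13 | intermediate
31 | CNP0164890.1, 19-acetoxy-2,3-dihydroxylabd-7-en-15-oic acid of the ent series | CC(=O)OC[C@@]1(C)[C@H]2CC=C(C)[C@@H](CC[C@@H](C)CC(=O)O)[C@]2(C)C[C@H](O)[C@@H]1O | target

**Step count and risk**

Total step count: 22. Longest linear sequence: 20 (steps 1–17 and 20–22); the side-chain branch is steps 18–19.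

Steps most likely to fail:

1. Step 8 (key step). A 1,2-hydride shift from C19 may compete with the acyl shift, and the β-keto aldehyde may lose its formyl carbon during the reaction or work-up. The fallback keeps the ring contraction but avoids the β-dicarbonyl; it sets out from 9 and comes back at 13. Compound 9 would be silylated (t-BuMe2SiOTf, 2,6-lutidine) to the epoxy silyl ether F1. Treatment with MeAl(OAr)2 (Ar = 4-bromo-2,6-di-tert-butylphenyl) in CH2Cl2 at −78 °C should trigger the epoxy silyl ether to β-siloxy aldehyde rearrangement, in which the siloxy-bearing C3 migrates to C4 anti to the epoxide oxygen, giving the ring-contracted siloxy aldehyde F2. NaBH4 would then give the siloxy alcohol F3 and Ac2O/pyridine the siloxy acetate F4. HF·pyridine (non-basic, to avoid acetyl migration) would free the hydroxy acetate F5, and Dess–Martin oxidation of F5 gives 13.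

2. Step 6. Oxygen delivery to the face shielded by the C10 methyl may be incomplete (poor facial selectivity), or the allylic alcohol may be oxidised instead of epoxidised. The fallback replaces hydroxyl direction by catalyst control; it sets out from 8 and comes back at 10. MnO2 would oxidise 8 to the dienone F6. A primary-amine salt of a 9-amino-9-deoxy-epi-cinchona alkaloid (10 mol %) with 50 % aq. H2O2 in dioxane should then epoxidise F6 through the iminium ion of the unhindered C3 ketone only. The quinine- or quinidine-derived pseudo-enantiomer would be chosen to place the oxygen syn to the C10 methyl, giving 10 directly.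

3. Step 15. The ketone between a quaternary carbon and a trisubstituted alkene may react sluggishly, and the Lewis-acidic titanium reagent may strip the acetonide. The fallback uses a two-stage Peterson olefination on a base-stable substrate; it sets out from 18 and comes back at 19. K2CO3/MeOH would remove the acetate to give the hydroxy ketone F7, and t-BuMe2SiCl/imidazole the silyl ether F8. Me3SiCH2Li/CeCl3 in THF at −78 °C should add 1,2 to the C9 ketone from the face opposite the C10 methyl to give the β-hydroxysilane F9. KH in THF would eliminate F9 to the silyl diene F10, Bu4NF would give the diene alcohol F11, and Ac2O/pyridine converts F11 into 19.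

**Further compounds**

F1 | step 8 | 3-O-tert-butyldimethylsilyl ether of 9 | C[C@@]12O[C@@H]1[C@H](O[Si](C)(C)C(C)(C)C)CC[C@@]3(C)C(=O)C(C)=CC[C@H]23
F2 | step 8 | ring-contracted 3-siloxy-9-oxo-7-en-19-al (siloxy group equatorial) | O=C[C@@]1(C)[C@H]2CC=C(C)C(=O)[C@]2(C)CC[C@H]1O[Si](C)(C)C(C)(C)C
F3 | step 8 | 19-hydroxy-3-siloxy-7-en-9-one | OC[C@@]1(C)[C@H]2CC=C(C)C(=O)[C@]2(C)CC[C@H]1O[Si](C)(C)C(C)(C)C
F4 | step 8 | 19-acetoxy-3-siloxy-7-en-9-one | CC(=O)OC[C@@]1(C)[C@H]2CC=C(C)C(=O)[C@]2(C)CC[C@H]1O[Si](C)(C)C(C)(C)C
F5 | step 8 | 19-acetoxy-3-hydroxy-7-en-9-one | CC(=O)OC[C@@]1(C)[C@H]2CC=C(C)C(=O)[C@]2(C)CC[C@H]1O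
F6 | step 6 | seven-membered-ring dienone (3-oxo analogue of 8) | CC1=CC(=O)CC[C@@]2(C)C(=O)C(C)=CC[C@H]12
F7 | step 15 | 19-hydroxy analogue of 18 | OC[C@@]1(C)[C@H]2CC=C(C)C(=O)[C@]2(C)C[C@@H]3OC(C)(C)O[C@H]13
F8 | step 15 | 19-O-tert-butyldimethylsilyl ether of F7 | CC(C)(C)[Si](C)(C)OC[C@@]1(C)[C@H]2CC=C(C)C(=O)[C@]2(C)C[C@@H]3OC(C)(C)O[C@H]13
F9 | step 15 | 9-hydroxy-9-(trimethylsilylmethyl) adduct of F8 | CC(C)(C)[Si](C)(C)OC[C@@]1(C)[C@H]2CC=C(C)[C@@](C[Si](C)(C)C)(O)[C@]2(C)C[C@@H]3OC(C)(C)O[C@H]13
F10 | step 15 | 19-O-silyl analogue of 19 | CC(C)(C)[Si](C)(C)OC[C@@]1(C)[C@H]2CC=C(C)C(=C)[C@]2(C)C[C@@H]3OC(C)(C)O[C@H]13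
F11 | step 15 | 19-hydroxy analogue of 19 | OC[C@@]1(C)[C@H]2CC=C(C)C(=C)[C@]2(C)C[C@@H]3OC(C)(C)O[C@H]13
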